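## Retrosynthetic overview

1. The target is reached by late β-face epoxidation of the 1(10)-Z olefin; before that the C3 ketone is unmasked from a 1,3-dithiane, the exo-methylene comes from an Eschenmoser methylenation and the C8 ester from acylation.
2. Key disconnection C6–C7: a samarium ketyl (umpoled C6 aldehyde) adds to the β-carbon C7 of an E-γ-hydroxy enoate and then lactonises, so the ten-membered carbocycle and the trans-γ-lactone form in one step.
3. The open-chain precursor comes from proline α-aminoxylation (C8–O) and Horner–Wadsworth–Emmons olefination (C7=C11); C2–C3 is made by alkylating a lithiated dithiane (acyl anion at C3) with a nerol-derived Z-allylic chloride.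
4. The C3–C6/C15 unit comes from methyl 4-oxobutanoate by organocatalytic α-hydroxymethylation (sets C4); its γ-lactone masks both the C6 aldehyde and the C15 hydroxyl.
5. Ring order: carbocycle and lactone together (step 7), oxirane last (step 11).

Assumption: atoms carry germacranolide numbers throughout (C1/C10 oxirane, C3 ketone, C4 bearing C15H2OH, C6–O/C7 lactone junction, C8 ester, C11–C13 lactone); SmI2, LiN(iPr)2 and LiN(SiMe3)2 are used as commercial solutions.

## Route

Step 1
Reactants: 1 nerol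
Product: 2 neryl chloride
Conditions: NCS, Me2S, CH2Cl2, −40 to 0 °C
Reagents that add atoms: N-chlorosuccinimide, ClN1C(=O)CCC1=O
Why: Corey–Kim chlorination displaces the alkoxysulfonium group by SN2 at the primary allylic carbon without allylic transposition, so the Z geometry of the future C1=C10 olefin is kept.

Step 2
Reactants: 2 neryl chloride
Product: 4 (2Z)-1-chloro-6,6-dimethoxy-3-methylhex-2-ene, via chloro aldehyde 3 (not isolated)
Conditions: O3 (1.0 equiv), CH2Cl2, −78 °C; PPh3, −78 to 0 °C; then HC(OMe)3, pyridinium p-toluenesulfonate (cat.), MeOH, 0 °C to rt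
Reagents that add atoms: trimethyl orthoformate, COC(OC)OC
Why: Chemoselective ozonolysis cleaves the electron-rich isopropylidene olefin (the other olefin is deactivated by the allylic chlorine), and acetalisation masks the aldehyde for the organolithium step.

Step 3
Reactants: 5 methyl 4-oxobutanoate
Product: 7 (4S)-4-(1,3-dithian-2-yl)oxolan-2-one, via hydroxy aldehyde 6 (not isolated)
Conditions: aq. HCHO, (R)-2-[diphenyl(trimethylsilyloxy)methyl]pyrrolidine (10 mol%), pH 7 phosphate buffer, toluene, rt; extractive work-up; then HS(CH2)3SH, BF3·OEt2 (20 mol%), CH2Cl2, 0 °C to rt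
Reagents that add atoms: formaldehyde, C=O; propane-1,3-dithiol, SCCCS
Why: Enamine-catalysed α-hydroxymethylation (organocatalytic cross-aldol with formaldehyde) sets C4, the (R)-diarylprolinol silyl ether shielding one enamine face to give the (S)-aldehyde, which is trapped at once by acid-catalysed dithioacetalisation and lactonisation before it can epimerise.

Step 4
Reactants: 7 (4S)-4-(1,3-dithian-2-yl)oxolan-2-one; 4 (2Z)-1-chloro-6,6-dimethoxy-3-methylhex-2-ene
Product: 9 (4Z)-4-methyl-6-{2-[(3S)-5-oxooxolan-3-yl]-1,3-dithian-2-yl}hex-4-enal, via dimethyl acetal 8 (not isolated)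
Conditions: LiN(iPr)2 (1.1 equiv), THF, −78 °C; n-BuLi (2.2 equiv), −78 to −25 °C; 4 (1.0 equiv), −78 to 0 °C; then 1 M HCl, THF, rt
Reagents that add atoms: water, O
Why: Corey–Seebach alkylation of an acyl anion equivalent: the lactone is first protected as its lithium enolate, the dithiane C–H is then lithiated, and this more reactive carbanion is alkylated selectively by the allylic chloride (SN2, Z retained); the acid work-up reprotonates the enolate and hydrolyses the acetal, and C4 is not touched.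

Step 5
Reactants: 9 (4Z)-4-methyl-6-{2-[(3S)-5-oxooxolan-3-yl]-1,3-dithian-2-yl}hex-4-enal; 10 trimethyl phosphonoacetate
Product: 13 methyl (2E,4R,6Z)-4-hydroxy-6-methyl-8-{2-[(3S)-5-oxooxolan-3-yl]-1,3-dithian-2-yl}octa-2,6-dienoate, via anilinooxy aldehyde 11 (not isolated), via anilinooxy enoate 12 (not isolated)
Conditions: PhNO (1.0 equiv), L-proline (20 mol%), DMSO, rt; then 10, LiCl, DBU, MeCN, 0 °C; then Zn, AcOH, rt
Reagents that add atoms: nitrosobenzene, O=Nc1ccccc1
Why: Proline-catalysed α-aminoxylation (enamine attack on the nitroso oxygen through the hydrogen-bonded chair transition state) sets C8 as R with L-proline, the labile product is trapped by a Masamune–Roush Horner–Wadsworth–Emmons olefination to the E-enoate, and zinc cleaves the N–O bond.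

Step 6
Reactants: 13 methyl (2E,4R,6Z)-4-hydroxy-6-methyl-8-{2-[(3S)-5-oxooxolan-3-yl]-1,3-dithian-2-yl}octa-2,6-dienoate
Product: 14 methyl (2E,4R,6Z)-4-hydroxy-8-{2-[(3S)-5-hydroxyoxolan-3-yl]-1,3-dithian-2-yl}-6-methylocta-2,6-dienoate (lactol; both anomers)
Conditions: disiamylborane (3 equiv; from BH3·SMe2 and 2-methylbut-2-ene), THF, 0 °C to rt; H2O work-up
Reagents that add atoms: none
Why: Partial reduction of a γ-lactone to the lactol by a hindered dialkylborane, which leaves the conjugated methyl ester, the dithiane and the trisubstituted olefin alone; the lactol is the masked C6 aldehyde and C15 hydroxyl.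

Step 7
Reactants: 14 methyl (2E,4R,6Z)-4-hydroxy-8-{2-[(3S)-5-hydroxyoxolan-3-yl]-1,3-dithian-2-yl}-6-methylocta-2,6-dienoate
Product: 16 (1(10)Z,4S,6R,7R,8R)-8,15-dihydroxy-3,3-(propane-1,3-diyldisulfanediyl)-13-norgermacr-1(10)-en-12,6-olide (trans-fused lactone), via ring-closed hydroxy ester 15 (not isolated)
Conditions: SmI2 (0.1 M in THF, 4 equiv, syringe pump over 8 h), t-BuOH (4 equiv), THF (0.002 M in 14), rt; aq. KNaC4H4O6 work-up; then pyridinium p-toluenesulfonate (cat.), CH2Cl2, rt
Reagents that add atoms: none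
Why: Proposed new method: the open hydroxy-aldehyde tautomer of the lactol is reduced by divalent samarium to a ketyl, in which the normally electrophilic C6 is a nucleophilic radical (carbonyl umpolung), and this adds 10-exo to the electrophilic β-carbon C7 of the E-enoate, the ester radical is reduced to the trivalent samarium enolate and protonated by t-BuOH, and the C6 samarium alkoxide closes the γ-lactone; C7 is expected to form by attack anti to the C8–O bond with the ring chain in the inside position (Felkin–Anh-type model for radical addition to γ-oxygenated enoates), and C6 by the extended anti arrangement of C5–C6 and C7–C8 in the ten-membered transition state, which leads to the trans-fused lactone; the closest known reactions are the SmI2-mediated aldehyde–acrylate reductive coupling to γ-lactones and SmI2 ketyl–olefin cyclisations to medium rings.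

Step 8
Reactants: 16 (1(10)Z,4S,6R,7R,8R)-8,15-dihydroxy-3,3-(propane-1,3-diyldisulfanediyl)-13-norgermacr-1(10)-en-12,6-olide; 17 (2R)-2-methylbutanoic acid
Product: 19 (1(10)Z,4S,6R,7S,8R)-8-[(2R)-2-methylbutanoyloxy]-3,3-(propane-1,3-diyldisulfanediyl)-15-(triethylsilyloxy)-13-norgermacr-1(10)-en-12,6-olide, via silyl ether 18 (not isolated)
Conditions: Et3SiCl (1.05 equiv), imidazole, CH2Cl2, −78 to −20 °C; then 17, N,N'-diisopropylcarbodiimide, 4-(dimethylamino)pyridine (cat.), CH2Cl2, 0 °C to rt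
Reagents that add atoms: chlorotriethylsilane, CC[Si](Cl)(CC)CC
Why: Selective silylation of the primary C15 hydroxyl over the hindered secondary C8 hydroxyl is followed by Steglich esterification of C8–OH with the enantiopure acid; no stereocentre is touched, and low temperature with catalytic DMAP avoids epimerising the acid.

Step 9
Reactants: 19 (1(10)Z,4S,6R,7S,8R)-8-[(2R)-2-methylbutanoyloxy]-3,3-(propane-1,3-diyldisulfanediyl)-15-(triethylsilyloxy)-13-norgermacr-1(10)-en-12,6-olide
Product: 22 (1(10)Z,4S,6R,7S,8R)-8-[(2R)-2-methylbutanoyloxy]-3,3-(propane-1,3-diyldisulfanediyl)-15-(triethylsilyloxy)germacra-1(10),11(13)-dien-12,6-olide, via Mannich base 20 (not isolated), via ammonium iodide 21 (not isolated)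
Conditions: LiN(SiMe3)2 (1.1 equiv), THF, −78 °C; CH2=NMe2+ I−, −78 to 0 °C; then MeI (3 equiv), MeOH/CH2Cl2, rt; aq. NaHCO3, rt
Reagents that add atoms: N,N-dimethylmethyleneiminium iodide, C=[N+](C)C.[I-]
Why: Eschenmoser methylenation: the γ-lactone, about five pKa units more acidic than the hindered acyclic ester, is enolised selectively, the enolate undergoes a Mannich reaction, and quaternisation with mild-base elimination installs the exo-methylene without touching C7.

Step 10
Reactants: 22 (1(10)Z,4S,6R,7S,8R)-8-[(2R)-2-methylbutanoyloxy]-3,3-(propane-1,3-diyldisulfanediyl)-15-(triethylsilyloxy)germacra-1(10),11(13)-dien-12,6-olide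
Product: 24 (1(10)Z,4S,6R,7S,8R)-15-hydroxy-8-[(2R)-2-methylbutanoyloxy]-3-oxogermacra-1(10),11(13)-dien-12,6-olide, via ketone silyl ether 23 (not isolated)
Conditions: PhI(OCOCF3)2 (1.5 equiv), MeCN/H2O 9:1, 0 °C to rt, 1 h; NaHCO3 quench
Reagents that add atoms: water, O
Why: Oxidative dithiane hydrolysis with the trivalent iodine reagent unmasks the C3 ketone without base, so C4 is not epimerised, and the trifluoroacetic acid released cleaves the primary triethylsilyl ether in the same pot.

Step 11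
Reactants: 24 (1(10)Z,4S,6R,7S,8R)-15-hydroxy-8-[(2R)-2-methylbutanoyloxy]-3-oxogermacra-1(10),11(13)-dien-12,6-olide
Product: 25 CNP0219035.1, (1R,4S,6R,7S,8R,10S)-1,10-epoxy-15-hydroxy-8-[(2R)-2-methylbutanoyloxy]-3-oxogermacr-11(13)-en-12,6-olide
Conditions: mCPBA (1.1 equiv), NaHCO3, CH2Cl2, −20 to 0 °C
Reagents that add atoms: 3-chloroperoxybenzoic acid, OOC(=O)c1cccc(Cl)c1
Why: Prilezhaev epoxidation is chemoselective for the electron-rich trisubstituted Z olefin over the electron-poor exo-methylene and stereospecifically gives the cis-oxirane; attack is predicted on the β face (the side of the C8 ester, whose carbonyl can hydrogen-bond the peracid, the α face being turned toward the ring interior), which sets 1R,10S, but this facial preference is not secured by precedent.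

## Compound list

1 | nerol, (2Z)-3,7-dimethylocta-2,6-dien-1-ol | CC(C)=CCC/C(C)=C\CO | starting material
2 | neryl chloride, (2Z)-1-chloro-3,7-dimethylocta-2,6-diene | CC(C)=CCC/C(C)=C\CCl | intermediate
3 | (4Z)-6-chloro-4-methylhex-4-enal | O=CCC/C(C)=C\CCl | intermediate
4 | (2Z)-1-chloro-6,6-dimethoxy-3-methylhex-2-ene | COC(OC)CC/C(C)=C\CCl | intermediate
5 | methyl 4-oxobutanoate | COC(=O)CCC=O | starting material
6 | methyl (3S)-3-formyl-4-hydroxybutanoate | COC(=O)C[C@@H](CO)C=O | intermediate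
7 | (4S)-4-(1,3-dithian-2-yl)oxolan-2-one | O=C1C[C@@H](CO1)C2SCCCS2 | intermediate
8 | (4S)-4-{2-[(2Z)-6,6-dimethoxy-3-methylhex-2-en-1-yl]-1,3-dithian-2-yl}oxolan-2-one | O=C1C[C@@H](CO1)C2(C/C=C(C)\CCC(OC)OC)SCCCS2 | intermediate
9 | (4Z)-4-methyl-6-{2-[(3S)-5-oxooxolan-3-yl]-1,3-dithian-2-yl}hex-4-enal | O=C1C[C@@H](CO1)C2(C/C=C(C)\CCC=O)SCCCS2 | intermediate
10 | trimethyl phosphonoacetate | COC(=O)CP(=O)(OC)OC | starting material
11 | (2R,4Z)-2-(anilinooxy)-4-methyl-6-{2-[(3S)-5-oxooxolan-3-yl]-1,3-dithian-2-yl}hex-4-enal | O=C1C[C@@H](CO1)C2(C/C=C(C)\C[C@@H](ONc3ccccc3)C=O)SCCCS2 | intermediate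
12 | methyl (2E,4R,6Z)-4-(anilinooxy)-6-methyl-8-{2-[(3S)-5-oxooxolan-3-yl]-1,3-dithian-2-yl}octa-2,6-dienoate | O=C1C[C@@H](CO1)C2(C/C=C(C)\C[C@@H](ONc3ccccc3)/C=C/C(=O)OC)SCCCS2 | intermediate
13 | methyl (2E,4R,6Z)-4-hydroxy-6-methyl-8-{2-[(3S)-5-oxooxolan-3-yl]-1,3-dithian-2-yl}octa-2,6-dienoate | O=C1C[C@@H](CO1)C2(C/C=C(C)\C[C@@H](O)/C=C/C(=O)OC)SCCCS2 | intermediate
14 | methyl (2E,4R,6Z)-4-hydroxy-8-{2-[(3S)-5-hydroxyoxolan-3-yl]-1,3-dithian-2-yl}-6-methylocta-2,6-dienoate (lactol, both anomers) | OC1C[C@@H](CO1)C2(C/C=C(C)\C[C@@H](O)/C=C/C(=O)OC)SCCCS2 | intermediate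
15 | methyl (1(10)Z,4S,6R,7S,8R)-6,8,15-trihydroxy-3,3-(propane-1,3-diyldisulfanediyl)-13-norgermacr-1(10)-en-12-oate | COC(=O)C[C@H]1[C@H](O)C[C@@H](CO)C2(SCCCS2)C/C=C(C)\C[C@H]1O | intermediate
16 | (1(10)Z,4S,6R,7R,8R)-8,15-dihydroxy-3,3-(propane-1,3-diyldisulfanediyl)-13-norgermacr-1(10)-en-12,6-olide (6βH,7αH trans-lactone; 8β-OH; 4β-CH2OH) | O=C1O[C@@H]2C[C@@H](CO)C3(SCCCS3)C/C=C(C)\C[C@@H](O)[C@H]2C1 | intermediate
17 | (2R)-2-methylbutanoic acid | CC[C@@H](C)C(=O)O | starting material
18 | 15-O-triethylsilyl ether of 16 | O=C1O[C@@H]2C[C@@H](CO[Si](CC)(CC)CC)C3(SCCCS3)C/C=C(C)\C[C@@H](O)[C@H]2C1 | intermediate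
19 | (1(10)Z,4S,6R,7S,8R)-8-[(2R)-2-methylbutanoyloxy]-3,3-(propane-1,3-diyldisulfanediyl)-15-(triethylsilyloxy)-13-norgermacr-1(10)-en-12,6-olide | O=C1O[C@@H]2C[C@@H](CO[Si](CC)(CC)CC)C3(SCCCS3)C/C=C(C)\C[C@@H](OC(=O)[C@H](C)CC)[C@H]2C1 | intermediate
20 | 11-(dimethylaminomethyl) derivative of 19 (C11 epimers) | O=C1O[C@@H]2C[C@@H](CO[Si](CC)(CC)CC)C3(SCCCS3)C/C=C(C)\C[C@@H](OC(=O)[C@H](C)CC)[C@H]2C1CN(C)C | intermediate
21 | 11-(trimethylammoniomethyl) iodide of 19 (C11 epimers) | O=C1O[C@@H]2C[C@@H](CO[Si](CC)(CC)CC)C3(SCCCS3)C/C=C(C)\C[C@@H](OC(=O)[C@H](C)CC)[C@H]2C1C[N+](C)(C)C.[I-] | intermediate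
22 | (1(10)Z,4S,6R,7S,8R)-8-[(2R)-2-methylbutanoyloxy]-3,3-(propane-1,3-diyldisulfanediyl)-15-(triethylsilyloxy)germacra-1(10),11(13)-dien-12,6-olide | C=C1C(=O)O[C@@H]2C[C@@H](CO[Si](CC)(CC)CC)C3(SCCCS3)C/C=C(C)\C[C@@H](OC(=O)[C@H](C)CC)[C@@H]12 | intermediate
23 | (1(10)Z,4S,6R,7S,8R)-8-[(2R)-2-methylbutanoyloxy]-3-oxo-15-(triethylsilyloxy)germacra-1(10),11(13)-dien-12,6-olide | C=C1C(=O)O[C@@H]2C[C@@H](CO[Si](CC)(CC)CC)C(=O)C/C=C(C)\C[C@@H](OC(=O)[C@H](C)CC)[C@@H]12 | intermediate
24 | (1(10)Z,4S,6R,7S,8R)-15-hydroxy-8-[(2R)-2-methylbutanoyloxy]-3-oxogermacra-1(10),11(13)-dien-12,6-olide | C=C1C(=O)O[C@@H]2C[C@@H](CO)C(=O)C/C=C(C)\C[C@@H](OC(=O)[C@H](C)CC)[C@@H]12 | intermediate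
25 | CNP0219035.1, (1R,4S,6R,7S,8R,10S)-1,10-epoxy-15-hydroxy-8-[(2R)-2-methylbutanoyloxy]-3-oxogermacr-11(13)-en-12,6-olide | C=C1C(=O)O[C@@H]2C[C@@H](CO)C(=O)C[C@H]3O[C@@]3(C)C[C@@H](OC(=O)[C@H](C)CC)[C@@H]12 | target

## Step count and risks

Total step count: 11. Longest linear sequence: 10 steps (nerol 1 to 25 through steps 1, 2 and 4–11); the branch from methyl 4-oxobutanoate is 9 steps.

Steps most likely to fail:

- **Step 7 (ketyl macro-lactonisation).** Risks are the ten-membered ring closure, slow opening of the lactol, and the C6/C7 configuration, which rests on a model only. The fallback sets out from 14: an N-heterocyclic carbene (triazolium precatalyst, KN(SiMe3)2 cat., toluene, high dilution) turns the lactol aldehyde into its Breslow acyl anion equivalent, which adds intramolecularly to C7 (Stetter reaction) to give the ten-membered keto ester F1. Chelation-controlled reduction of the C6 ketone with Zn(BH4)2 and acid lactonisation then return to 16.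

- **Step 11 (epoxide face).** If the peracid prefers the α face, the fallback sets out from 24: NBS in aqueous dimethoxyethane gives, by anti opening of the α-bromonium ion at the tertiary carbon, the bromohydrin F4. Ag2O in CH2Cl2 closes it with inversion at C1 to the β-oxirane, returning to 25.

- **Step 4 (dianion alkylation).** Risks are competing alkylation or decomposition of the lactone enolate. The fallback sets out from 4: 2-lithio-1,3-dithiane (from 1,3-dithiane and n-BuLi) is alkylated with 4 to give the alkyl dithiane F2. F2 is lithiated again (n-BuLi, THF/HMPA) and added in 1,4-fashion, trans to the alkoxy group, to the known auxiliary butenolide (5S)-5-[(1S,2R,5S)-menthyloxy]furan-2(5H)-one, giving the trans adduct F3. NaBH4/KOH followed by aq. HCl (loss of menthol, lactone closure, acetal hydrolysis) returns to 9.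

Further compounds
F1 | step 7 | methyl (1(10)Z,4S,7R,8R)-8,15-dihydroxy-6-oxo-3,3-(propane-1,3-diyldisulfanediyl)-13-norgermacr-1(10)-en-12-oate | COC(=O)C[C@H]1C(=O)C[C@@H](CO)C2(SCCCS2)C/C=C(C)\C[C@H]1O
F2 | step 4 | 2-[(2Z)-6,6-dimethoxy-3-methylhex-2-en-1-yl]-1,3-dithiane | COC(OC)CC/C(C)=C\CC1SCCCS1
F3 | step 4 | (4S,5S)-4-{2-[(2Z)-6,6-dimethoxy-3-methylhex-2-en-1-yl]-1,3-dithian-2-yl}-5-[(1S,2R,5S)-menthyloxy]oxolan-2-one | O=C1C[C@H](C2(C/C=C(C)\CCC(OC)OC)SCCCS2)[C@@H](O[C@H]3C[C@@H](C)CC[C@@H]3C(C)C)O1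
F4 | step 11 | (1S,4S,6R,7S,8R,10S)-1-bromo-10,15-dihydroxy-8-[(2R)-2-methylbutanoyloxy]-3-oxogermacr-11(13)-en-12,6-olide | C=C1C(=O)O[C@@H]2C[C@@H](CO)C(=O)C[C@H](Br)[C@@](C)(O)C[C@@H](OC(=O)[C@H](C)CC)[C@@H]12
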